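**Retrosynthetic overview**
- The strategy rests on the acyl chain C1–C21: it is unbranched and saturated, and its only functional group is the ester carbonyl C1, so the CH2–CH2 bond C4–C5 can be made by joining two primary alkyl radicals.
- No ring is formed and there is no stereocentre; the only ring, the benzene ring of the phenethyl group, is bought in with the alcohol.
- The C1–C4 piece, with the phenethyl ester already in place, comes from glutaric anhydride (1) and 2-phenylethanol (2), which give the half ester 3 (C–O bond).
- The key C4–C5 disconnection: 3 and stearic acid (4) each lose CO2 at a platinum anode, and the two radicals combine to give the target 5.

Key step: step 2

Assumption: "phenylethyl" is read as 2-phenylethyl (phenethyl), as the SMILES shows.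

**Step 1**
Reactants: 1 glutaric anhydride; 2 2-phenylethanol
Product: 3 5-oxo-5-(2-phenylethoxy)pentanoic acid (mono(2-phenylethyl) glutarate)
Conditions: DMAP (10 mol %), toluene, 90 °C; extraction into aq. NaHCO3, then acidification with HCl
Reagents that add atoms: none
Why: Alcoholysis of a cyclic anhydride (nucleophilic acyl substitution with DMAP acyl-transfer catalysis) should stop at the half ester, because the carboxylic acid set free is not activated, and the symmetrical anhydride leaves no regiochemical question.

**Step 2**
Reactants: 3 mono(2-phenylethyl) glutarate; 4 stearic acid (octadecanoic acid, 3.5 equiv)
Product: 5 2-phenylethyl heneicosanoate
Conditions: NaOMe (5 mol % of total acid), MeOH with a heptane upper layer, smooth Pt foil anode, Pt cathode, undivided cell, constant current about 0.3 A cm−2, 45 °C, stopped when 3 is consumed and the electrolyte is still acidic; AcOH, then chromatography on silica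
Reagents that add atoms: none
Why: Mixed (crossed) Kolbe electrolysis: at the platinum anode the carboxylates of 3 and 4 are each oxidised by one electron, the acyloxy radicals lose CO2, and the resulting 3-(2-phenylethoxycarbonyl)propyl and heptadecyl radicals combine in the concentrated radical layer at the electrode to form the C4–C5 bond, while protons are reduced to H2 at the cathode. The closest known reaction type is the anodic cross-coupling of a fatty acid with a dicarboxylic acid half ester, the classical way to lengthen a saturated chain. No ring is closed and no stereocentre is created, so the only selectivities required are cross- over homo-coupling and radical coupling over further oxidation to a cation (Hofer–Moest pathway). The first is secured statistically by the excess of cheap 4, so that nearly every ester-bearing radical should meet a heptadecyl partner; the second by both radicals being unstabilised primary ones (the ester carbonyl is two CH2 groups away from the radical carbon), together with smooth platinum, high current density and a weakly acidic medium. The free 4 that remains keeps the bulk electrolyte acidic once 3 has been consumed, which should suppress methanolysis of the phenethyl ester, and the phenyl ring, held away from the reacting carboxylate by the OCH2CH2 spacer, is not expected to be oxidised at the carboxylate-covered electrode.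

**Compound list**
1 | glutaric anhydride (oxane-2,6-dione) | O=C1CCCC(=O)O1 | starting material
2 | 2-phenylethanol | OCCc1ccccc1 | starting material
3 | 5-oxo-5-(2-phenylethoxy)pentanoic acid (mono(2-phenylethyl) glutarate) | OC(=O)CCCC(=O)OCCc1ccccc1 | intermediate
4 | stearic acid (octadecanoic acid) | CCCCCCCCCCCCCCCCCC(=O)O | starting material
5 | 2-phenylethyl heneicosanoate | CCCCCCCCCCCCCCCCCCCCC(=O)OCCc1ccccc1 | target

**Step count and risks**
Total step count: 2. Longest linear sequence: 2 steps (1 and 2 to 3, then 3 and 4 to 5). The route has only two steps, so both are ranked and there is no third.

Most likely to fail, step 2. Several processes can lower the efficiency here:
- statistical homo-coupling of each radical with its own kind, which wastes part of 3;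
- coating of the anode by waxy, methanol-insoluble products, which raises the cell voltage and favours over-oxidation of the radicals to cations;
- ester exchange with methanol if the solution near the cathode turns basic.

The fallback makes the same C4–C5 bond by a polar, copper-catalysed alkyl–alkyl coupling in which cross-selectivity is built in. It sets out from 2, which is acylated with commercially available 4-bromobutanoyl chloride (CH2Cl2, 0 °C to room temperature) to give 2-phenylethyl 4-bromobutanoate F1. Commercially available 1-bromoheptadecane is converted with magnesium in THF into heptadecylmagnesium bromide F2. This is added slowly to F1 in THF containing Li2CuCl4 (3 mol %) and N-methylpyrrolidone at 0 to 20 °C (Kochi-type coupling of a Grignard reagent with a primary alkyl bromide, conditions under which ester groups are tolerated). The coupling should give 5 directly, so the fallback comes back to the route at 5.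

Second, step 1. The ring opening may stay incomplete, a second esterification may give some diester, and hydrolysis of the anhydride by adventitious water would give glutaric acid, which would take part in the electrolysis if carried through. The fallback replaces the desymmetrising ring opening by a pre-differentiated diester. It sets out from 2, which is esterified with commercially available 5-tert-butoxy-5-oxopentanoic acid (mono-tert-butyl glutarate) under Steglich conditions (DCC, DMAP cat., CH2Cl2, room temperature) to give tert-butyl 2-phenylethyl pentanedioate F3. The tert-butyl ester is then cleaved with trifluoroacetic acid in CH2Cl2 at room temperature; the primary phenethyl ester is stable to these conditions. This should give 3, where the fallback comes back to the route.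

**Further compounds**
F1 | step 2 | 2-phenylethyl 4-bromobutanoate | BrCCCC(=O)OCCc1ccccc1
F2 | step 2 | heptadecylmagnesium bromide | CCCCCCCCCCCCCCCCC[Mg]Br
F3 | step 1 | tert-butyl 2-phenylethyl pentanedioate | CC(C)(C)OC(=O)CCCC(=O)OCCc1ccccc1
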